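Its constants are made up; the run is a simulation.

One per minute is the unit of the quantity worth carrying from alder to a second flask.

| flask | substrate | reagent | free catalyst | second catalyst | time | remark |
|---|---|---|---|---|---|---|
| oak | 0.24 M (fed, over 3.0 min) | 0.700 equiv | 15 mol% | 0.2 mol% | 4.0 min | all else is in the flask from the start; the feed brings no volume worth counting |
| maple | 0.24 M | 0.700 equiv (fed, over 3.0 min) | 15 mol% | 0.2 mol% | 4.0 min | all else is in the flask from the start; the feed brings no volume worth counting |
| alder | 0.24 M | 0.700 equiv | 15 mol% | 0.2 mol% | 4.0 min | everything together at the start |

    reagent + second catalyst + intermediate → second catalyst + target (k1 = 200 M⁻² s⁻¹)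
    target → over-reaction product (k2 = 0.014 s⁻¹)
    substrate + free catalyst → free catalyst + intermediate (k3 = 3.9 M⁻¹ s⁻¹)

1. which flask leads in amount of over-reaction product, in percent of the substrate charged ("all alike" within 1.5 percentage points) (oak / maple / alder / all alike)
2. how much over-reaction product is there at the end, in percent of the substrate charged: oak
3. how much over-reaction product is there at the end, in percent of the substrate charged: maple
4. how much over-reaction product is there at the end, in percent of the substrate charged: alder

Start with alder, which you can reckon by hand. Free catalyst gives substrate a lifetime of 0.119 min, far shorter than the 4.0 min asked, so take the charge as intermediate from the start. Target then rises at 0.968 min⁻¹ of the charge, while over-reaction product starts flat.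

Now work with what is left. At 0.700 equiv, reagent is the limiting reagent of the step that makes target, and each turnover takes one intermediate and one reagent, so alder's excess of intermediate stays at 0.0720 M. The ratio of reagent to intermediate therefore decays exponentially from 0.700 at the gap rate, the first constant times second catalyst times that excess: 0.415 min⁻¹.

At 4.0 min the ratio is 0.133, which leaves 6.59 % of alder's reagent. Target plus over-reaction product is then 65.4 % of the substrate, on the way to a level of 70.0 %.

Late on, the rate of making target falls at 0.542 min⁻¹, slower than target decays, at 0.84 min⁻¹. Roughly, then, target trails at 7.41 %. I commit to 58.0 % over-reaction product for alder.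

My formula does not reach oak or maple. Each feed lasts 3.0 min, longer than the target half-life of 0.825 min, so I expect both below alder, without a number.

The forecast names alder, with 42.5 % for oak, 42.5 % for maple and 57 % for alder, and holds that “oak and maple come out nearly the same and well below alder”.

The run gives alder the lead: 42.4 % in oak, 42.2 % in maple, 57.5 % in alder. Alder has half of its substrate turnover up to 4.0 min done by 0.0824 min, long before half of its turnover of target, at 1.65 min, and it ends with 7.61 % target against maple's 15.4 %. Alder's reagent left reads 7.0 %, beside the 6.59 % from the gap rate. In a neighbour flask, alder with 0.8 mol% of second catalyst, the gap rate becomes 1.66 min⁻¹, which leaves 0.0394 % of the reagent and puts target plus over-reaction product close to the 70.0 % level. That run reads 66.2 % over-reaction product and 3.81 % target.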